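**Strategy.** Numbering follows the target, (4R,6S,8S,9S)-4,9-dibromo-8-chloro-1,5,5,9-tetramethylspiro[5.5]undec-1-ene (ring A: C1–C6; ring B: C6–C11). Ring A is closed last at C2–C3 by intramolecular enolate alkylation. The precursor is an acetylcyclohexane: ring B with its trans bromochloride, and on the quaternary C6 an acetyl group (C1, C2) plus a CMe2–CHBr–CH2OTf chain (C5, C4, C3). Because C6 is quaternary the ketone enolises only toward C2, and SN2 attack at primary C3 leaves the C4 bromide, set beforehand by organocatalytic α-bromination, untouched. C6 comes from an enantioselective Diels–Alder reaction, C8/C9 from chlorolactonisation and bromide opening with retention.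

Key step: step 12

Assumption (chemistry): the oxazaborolidinium catalyst is taken to differentiate the faces of the 2-tert-alkylacrolein as the usual model for 2-substituted acroleins predicts (formyl C–H···O contact, s-trans enal stacked on a phenyl group); this points to the (R)-configured catalyst for (R)-5, and the (S)-catalyst would be used if the opposite sense were found.

Step 1
Reactants: 1 methyl 3,3-dimethylpent-4-enoate
Product: 2 3,3-dimethylpent-4-enal
Conditions: iBu2AlH (1.05 equiv), CH2Cl2, −78 °C; aqueous tartrate work-up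
Reagents that add atoms: none
Why: Partial ester reduction with iBu2AlH at low temperature should stop at the aluminium hemiacetal, which releases the aldehyde on work-up.

Step 2
Reactants: 2 3,3-dimethylpent-4-enal
Product: 3 3,3-dimethyl-2-methylidenepent-4-enal
Conditions: 37% aq. CH2O, pyrrolidine (10 mol%), propionic acid (10 mol%), iPrOH, 45 °C
Reagents that add atoms: formaldehyde (C=O)
Why: Amine-catalysed α-methylenation (Mannich condensation, then loss of the amine) should work because the aldehyde has a single α-CH2 group.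

Step 3
Reactants: 3 3,3-dimethyl-2-methylidenepent-4-enal; 4 isoprene
Product: 5 (R)-4-methyl-1-(2-methylbut-3-en-2-yl)cyclohex-3-ene-1-carbaldehyde
Conditions: isoprene (3 equiv), (R)-3,3-diphenyl-1-(2-methylphenyl)tetrahydro-1H,3H-pyrrolo[1,2-c][1,3,2]oxazaborole (20 mol%), HN(SO2CF3)2 (20 mol%), CH2Cl2, −78 → −40 °C
Reagents that add atoms: none
Why: Catalytic enantioselective Diels–Alder reaction; the 2-substituted acrolein should give the "para" adduct with isoprene, and the chiral oxazaborolidinium cation shields one face of the enal so that the quaternary carbon (future C6) forms as R.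

Step 4
Reactants: 5 (R)-4-methyl-1-(2-methylbut-3-en-2-yl)cyclohex-3-ene-1-carbaldehyde
Product: 6 (R)-4-methyl-1-(2-methylbut-3-en-2-yl)cyclohex-3-ene-1-carboxylic acid
Conditions: NaClO2, NaH2PO4, 2-methylbut-2-ene (10 equiv), tBuOH/H2O, 0 °C → rt
Reagents that add atoms: sodium chlorite ([Na+].[O-]Cl=O)
Why: Pinnick oxidation of a non-enolisable aldehyde; the excess alkene scavenger intercepts HOCl so that both alkenes of the substrate should survive.

Step 5
Reactants: 6 (R)-4-methyl-1-(2-methylbut-3-en-2-yl)cyclohex-3-ene-1-carboxylic acid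
Product: 7 (1S,4R,6S)-6-chloro-1-methyl-4-(2-methylbut-3-en-2-yl)-2-oxabicyclo[2.2.2]octan-3-one (chlorine anti to the ring oxygen)
Conditions: 1,3-dichloro-5,5-dimethylhydantoin (0.55 equiv), CHCl3, −20 → 0 °C, dark
Reagents that add atoms: 1,3-dichloro-5,5-dimethylhydantoin (CC1(C)N(Cl)C(=O)N(Cl)C1=O)
Why: Chlorolactonisation; electrophilic chlorine should attack the electron-rich trisubstituted ring alkene in preference to the hindered vinyl group, and the carboxylate on C6 opens the chloronium ion at the tertiary carbon (Markovnikov) from its own face, so chlorine (future C8) ends anti to the lactone oxygen (future C9) and both centres are set relative to C6.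

Step 6
Reactants: 7 (1S,4R,6S)-6-chloro-1-methyl-4-(2-methylbut-3-en-2-yl)-2-oxabicyclo[2.2.2]octan-3-one
Product: 8 (1R,3S,4S)-4-bromo-3-chloro-4-methyl-1-(2-methylbut-3-en-2-yl)cyclohexane-1-carboxylic acid
Conditions: BBr3 (1.2 equiv), CH2Cl2, −78 → −30 °C; then H2O
Reagents that add atoms: boron tribromide (BrB(Br)Br)
Why: Lewis-acid cleavage of the tertiary alkyl–oxygen bond of the lactone; the anti-periplanar chlorine should assist ionisation (neighbouring-group participation) and bromide should open the chloronium ion at the tertiary carbon from the face the oxygen left, so C9 is brominated with retention and the trans bromochloride results.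

Step 7
Reactants: 8 (1R,3S,4S)-4-bromo-3-chloro-4-methyl-1-(2-methylbut-3-en-2-yl)cyclohexane-1-carboxylic acid
Product: 10 1-[(1R,3S,4S)-4-bromo-3-chloro-4-methyl-1-(2-methylbut-3-en-2-yl)cyclohexyl]ethan-1-one, via acid chloride 9 (not isolated)
Conditions: (COCl)2, cat. DMF, CH2Cl2, 0 °C → rt; then Me2CuLi (from MeLi and CuI), Et2O, −78 °C
Reagents that add atoms: oxalyl chloride (ClC(=O)C(=O)Cl; chlorine of 9); lithium dimethylcuprate ([Li+].C[Cu-]C; methyl group of 10)
Why: Acid chloride formation followed by acylation of a Gilman cuprate, which should stop at the ketone and leave the alkyl halides untouched at −78 °C.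

Step 8
Reactants: 10 1-[(1R,3S,4S)-4-bromo-3-chloro-4-methyl-1-(2-methylbut-3-en-2-yl)cyclohexyl]ethan-1-one
Product: 12 1-[(1R,3S,4S)-4-bromo-3-chloro-1-(4-hydroxy-2-methylbutan-2-yl)-4-methylcyclohexyl]ethan-1-one, via alkylborane 11 (not isolated)
Conditions: 9-BBN, THF, 0 °C → rt; then NaBO3·4H2O, H2O, rt
Reagents that add atoms: 9-borabicyclo[3.3.1]nonane (B1C2CCCC1CCC2; boron of 11); sodium perborate ([Na+].[O-]OB=O; oxygen of 12)
Why: Anti-Markovnikov hydroboration of the terminal alkene with 9-BBN, which should be much faster than reduction of the hindered ketone, then mild perborate oxidation of the C–B bond.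

Step 9
Reactants: 12 1-[(1R,3S,4S)-4-bromo-3-chloro-1-(4-hydroxy-2-methylbutan-2-yl)-4-methylcyclohexyl]ethan-1-one
Product: 13 3-[(1R,3S,4S)-1-acetyl-4-bromo-3-chloro-4-methylcyclohexyl]-3-methylbutanal
Conditions: Dess–Martin periodinane, NaHCO3, CH2Cl2, 0 °C → rt
Reagents that add atoms: none
Why: Dess–Martin oxidation of the primary alcohol under buffered, non-basic conditions that the alkyl halides should tolerate.

Step 10
Reactants: 13 3-[(1R,3S,4S)-1-acetyl-4-bromo-3-chloro-4-methylcyclohexyl]-3-methylbutanal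
Product: 15 1-[(1R,3S,4S)-4-bromo-1-[(3S)-3-bromo-4-hydroxy-2-methylbutan-2-yl]-3-chloro-4-methylcyclohexyl]ethan-1-one, via bromo aldehyde 14 (not isolated)
Conditions: (2R,5R)-2,5-diphenylpyrrolidine (20 mol%), PhCO2H (20 mol%), 4,4-dibromo-2,6-di-tert-butylcyclohexa-2,5-dien-1-one (1.1 equiv), CH2Cl2/pentane, −40 °C; then NaBH4, MeOH, −40 °C
Reagents that add atoms: 4,4-dibromo-2,6-di-tert-butylcyclohexa-2,5-dien-1-one (CC(C)(C)C1=CC(Br)(Br)C=C(C(C)(C)C)C1=O)
Why: Enamine-mediated enantioselective α-bromination of the aldehyde; the C2-symmetric amine shields one enamine face so that bromine should add to give the S centre (future C4, R in the target) under catalyst control, and immediate NaBH4 reduction of the aldehyde prevents epimerisation while the hindered methyl ketone reacts much more slowly.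

Step 11
Reactants: 15 1-[(1R,3S,4S)-4-bromo-1-[(3S)-3-bromo-4-hydroxy-2-methylbutan-2-yl]-3-chloro-4-methylcyclohexyl]ethan-1-one
Product: 16 (2S)-3-[(1R,3S,4S)-1-acetyl-4-bromo-3-chloro-4-methylcyclohexyl]-2-bromo-3-methylbutyl trifluoromethanesulfonate
Conditions: Tf2O, 2,6-lutidine, CH2Cl2, −78 °C; used at once
Reagents that add atoms: trifluoromethanesulfonic anhydride (O=S(=O)(OS(=O)(=O)C(F)(F)F)C(F)(F)F)
Why: O-sulfonylation of the primary alcohol with a hindered base at low temperature, too mild to close the bromohydrin to an epoxide.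

Step 12
Reactants: 16 (2S)-3-[(1R,3S,4S)-1-acetyl-4-bromo-3-chloro-4-methylcyclohexyl]-2-bromo-3-methylbutyl trifluoromethanesulfonate
Product: 17 (4R,6R,8S,9S)-4,9-dibromo-8-chloro-5,5,9-trimethylspiro[5.5]undecan-1-one
Conditions: LiN(SiMe3)2 (1.05 equiv), THF (0.01 M, slow addition of 16), −78 → −20 °C
Reagents that add atoms: none
Why: LiN(SiMe3)2 removes a proton from the acetyl methyl group, the only enolisable position because C6 is quaternary, and the enolate carbon (future C2) displaces the primary triflate at C3 by SN2 to close ring A. The closest known reaction type is the intramolecular alkylation (cycloalkylation) of a ketone enolate by a tethered sulfonate. Ring A closes in the 6-(enolendo)-exo-tet mode, an allowed mode for enolate ring closures. No stereocentre is formed: C4 keeps its configuration because the displacement takes place at C3, and C6, C8 and C9 are spectators. The step needs C-alkylation over O-alkylation and substitution over loss of HBr or TfOH; the lithium counter-ion in THF, the alignment of the enolate carbon with the C3–O bond in a six-membered transition state, low temperature and high dilution should secure this.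

Step 13
Reactants: 17 (4R,6R,8S,9S)-4,9-dibromo-8-chloro-5,5,9-trimethylspiro[5.5]undecan-1-one
Product: 18 (4R,6R,8S,9S)-4,9-dibromo-8-chloro-5,5,9-trimethylspiro[5.5]undec-1-en-1-yl trifluoromethanesulfonate
Conditions: KN(SiMe3)2 (1.1 equiv), THF, −78 °C; then N-(5-chloropyridin-2-yl)-bis(trifluoromethanesulfonyl)imide, −78 °C
Reagents that add atoms: N-(5-chloropyridin-2-yl)-bis(trifluoromethanesulfonyl)imide (FC(F)(F)S(=O)(=O)N(c1ccc(Cl)cn1)S(=O)(=O)C(F)(F)F)
Why: Kinetic enolate formation, possible only toward C2, and O-triflation with a reagent that reacts at −78 °C, which should outrun displacement of the hindered C4 bromide by the enolate.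

Step 14
Reactants: 18 (4R,6R,8S,9S)-4,9-dibromo-8-chloro-5,5,9-trimethylspiro[5.5]undec-1-en-1-yl trifluoromethanesulfonate
Product: 19 (4R,6S,8S,9S)-4,9-dibromo-8-chloro-1,5,5,9-tetramethylspiro[5.5]undec-1-ene
Conditions: Me2Zn (2 equiv), Pd(PPh3)4 (5 mol%), THF, 0 °C → rt
Reagents that add atoms: dimethylzinc (C[Zn]C)
Why: Negishi cross-coupling; zerovalent palladium should insert into the vinyl triflate and not into the unactivated secondary and tertiary alkyl halides, and transmetalation with Me2Zn then reductive elimination installs the C1 methyl group, fixing the C1=C2 alkene.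

**Compound list**

1 | methyl 3,3-dimethylpent-4-enoate | COC(=O)CC(C)(C)C=C | starting material
2 | 3,3-dimethylpent-4-enal | O=CCC(C)(C)C=C | intermediate
3 | 3,3-dimethyl-2-methylidenepent-4-enal | C=C(C=O)C(C)(C)C=C | intermediate
4 | isoprene (2-methylbuta-1,3-diene) | C=CC(C)=C | starting material
5 | (R)-4-methyl-1-(2-methylbut-3-en-2-yl)cyclohex-3-ene-1-carbaldehyde | O=C[C@]1(C(C)(C)C=C)CCC(C)=CC1 | intermediate
6 | (R)-4-methyl-1-(2-methylbut-3-en-2-yl)cyclohex-3-ene-1-carboxylic acid | OC(=O)[C@]1(C(C)(C)C=C)CCC(C)=CC1 | intermediate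
7 | (1S,4R,6S)-6-chloro-1-methyl-4-(2-methylbut-3-en-2-yl)-2-oxabicyclo[2.2.2]octan-3-one | O=C2[C@]1(C(C)(C)C=C)CC[C@](C)(O2)[C@@H](Cl)C1 | intermediate
8 | (1R,3S,4S)-4-bromo-3-chloro-4-methyl-1-(2-methylbut-3-en-2-yl)cyclohexane-1-carboxylic acid | OC(=O)[C@]1(C(C)(C)C=C)CC[C@](C)(Br)[C@@H](Cl)C1 | intermediate
9 | (1R,3S,4S)-4-bromo-3-chloro-4-methyl-1-(2-methylbut-3-en-2-yl)cyclohexane-1-carbonyl chloride (not isolated) | ClC(=O)[C@]1(C(C)(C)C=C)CC[C@](C)(Br)[C@@H](Cl)C1 | intermediate
10 | 1-[(1R,3S,4S)-4-bromo-3-chloro-4-methyl-1-(2-methylbut-3-en-2-yl)cyclohexyl]ethan-1-one | CC(=O)[C@]1(C(C)(C)C=C)CC[C@](C)(Br)[C@@H](Cl)C1 | intermediate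
11 | 9-{3-[(1R,3S,4S)-1-acetyl-4-bromo-3-chloro-4-methylcyclohexyl]-3-methylbutyl}-9-borabicyclo[3.3.1]nonane (not isolated) | CC(=O)[C@]1(C(C)(C)CCB2C3CCCC2CCC3)CC[C@](C)(Br)[C@@H](Cl)C1 | intermediate
12 | 1-[(1R,3S,4S)-4-bromo-3-chloro-1-(4-hydroxy-2-methylbutan-2-yl)-4-methylcyclohexyl]ethan-1-one | CC(=O)[C@]1(C(C)(C)CCO)CC[C@](C)(Br)[C@@H](Cl)C1 | intermediate
13 | 3-[(1R,3S,4S)-1-acetyl-4-bromo-3-chloro-4-methylcyclohexyl]-3-methylbutanal | CC(=O)[C@]1(C(C)(C)CC=O)CC[C@](C)(Br)[C@@H](Cl)C1 | intermediate
14 | (2S)-3-[(1R,3S,4S)-1-acetyl-4-bromo-3-chloro-4-methylcyclohexyl]-2-bromo-3-methylbutanal (not isolated) | CC(=O)[C@]1(C(C)(C)[C@H](Br)C=O)CC[C@](C)(Br)[C@@H](Cl)C1 | intermediate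
15 | 1-[(1R,3S,4S)-4-bromo-1-[(3S)-3-bromo-4-hydroxy-2-methylbutan-2-yl]-3-chloro-4-methylcyclohexyl]ethan-1-one | CC(=O)[C@]1(C(C)(C)[C@H](Br)CO)CC[C@](C)(Br)[C@@H](Cl)C1 | intermediate
16 | (2S)-3-[(1R,3S,4S)-1-acetyl-4-bromo-3-chloro-4-methylcyclohexyl]-2-bromo-3-methylbutyl trifluoromethanesulfonate | CC(=O)[C@]1(C(C)(C)[C@H](Br)COS(=O)(=O)C(F)(F)F)CC[C@](C)(Br)[C@@H](Cl)C1 | intermediate
17 | (4R,6R,8S,9S)-4,9-dibromo-8-chloro-5,5,9-trimethylspiro[5.5]undecan-1-one | O=C1CC[C@@H](Br)C(C)(C)[C@]12CC[C@](C)(Br)[C@@H](Cl)C2 | intermediate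
18 | (4R,6R,8S,9S)-4,9-dibromo-8-chloro-5,5,9-trimethylspiro[5.5]undec-1-en-1-yl trifluoromethanesulfonate | FC(F)(F)S(=O)(=O)OC1=CC[C@@H](Br)C(C)(C)[C@]12CC[C@](C)(Br)[C@@H](Cl)C2 | intermediate
19 | (4R,6S,8S,9S)-4,9-dibromo-8-chloro-1,5,5,9-tetramethylspiro[5.5]undec-1-ene | CC1=CC[C@@H](Br)C(C)(C)[C@]12CC[C@](C)(Br)[C@@H](Cl)C2 | target

Total step count: 14
Longest linear sequence: 14 steps (1 → 19; isoprene 4 enters in step 3)

**Steps most likely to fail**

Step 12. The enolate may react at oxygen to give the six-membered cyclic enol ether, or the base may strip HBr or TfOH from the β-bromo triflate. The fallback closes the same C2–C3 bond by a radical path and sets out from 10. Kinetic silylation (LiN(SiMe3)2, Me3SiCl, THF, −78 °C) should give the trimethylsilyl enol ether F1, and NBS (THF, 0 °C) the bromomethyl ketone F2. Heating F2 with catalytic CuBr and tris(2-pyridylmethyl)amine (1,2-dichloroethane, 80 °C) should start an atom-transfer radical cyclisation: the α-keto radical at C2 adds 6-endo to the vinyl group at C3 and the C4 radical takes bromine from F2. C4 is then set without control, so 17 is expected together with its C4 epimer F3, from which it would be separated by chromatography. The route is rejoined at 17.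

Step 6. Ionisation may go through an open tertiary cation, so that bromide enters from both faces, or a proton is lost to give allylic chlorides. The fallback uses interhalogen addition and 1,2-halogen interchange and sets out from 6. MeLi (2.2 equiv, Et2O, 0 °C) should convert the acid into the methyl ketone F4. Bu4N[BrCl2] (CH2Cl2, −20 °C) should add BrCl anti and in the Markovnikov sense through the half-chair that keeps the tert-alkyl group equatorial, giving the trans-diaxial adduct F5 (bromine at future C8 on the acetyl face, chlorine at future C9). Heating F5 (toluene, 100 °C) should bring about the dyotropic interchange of the two vicinal halogens, driven by relief of the 1,3-diaxial bromine/acetyl contact. The diequatorial isomer formed is 10, where the route is rejoined.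

Step 3. The hindered 2-tert-alkylacrolein may react slowly or with poor facial selectivity at the chiral Lewis acid. The fallback is a racemic cycloaddition with resolution and sets out from 3 and 4. Me2AlCl (CH2Cl2, −78 °C) should give the racemic aldehyde F6, and Pinnick oxidation the racemic acid F7. Crystallisation with 1-phenylethylamine, whichever enantiomer precipitates the R acid, should deliver the less soluble salt F8. Acidification returns 6.

**Further compounds**

F1 | step 12 | {1-[(1R,3S,4S)-4-bromo-3-chloro-4-methyl-1-(2-methylbut-3-en-2-yl)cyclohexyl]ethenyl}oxy(trimethyl)silane | C=C(O[Si](C)(C)C)[C@]1(C(C)(C)C=C)CC[C@](C)(Br)[C@@H](Cl)C1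
F2 | step 12 | 2-bromo-1-[(1R,3S,4S)-4-bromo-3-chloro-4-methyl-1-(2-methylbut-3-en-2-yl)cyclohexyl]ethan-1-one | BrCC(=O)[C@]1(C(C)(C)C=C)CC[C@](C)(Br)[C@@H](Cl)C1
F3 | step 12 | (4S,6R,8S,9S)-4,9-dibromo-8-chloro-5,5,9-trimethylspiro[5.5]undecan-1-one | O=C1CC[C@H](Br)C(C)(C)[C@]12CC[C@](C)(Br)[C@@H](Cl)C2
F4 | step 6 | 1-[(1R)-4-methyl-1-(2-methylbut-3-en-2-yl)cyclohex-3-en-1-yl]ethan-1-one | CC(=O)[C@]1(C(C)(C)C=C)CCC(C)=CC1
F5 | step 6 | 1-[(1R,3R,4R)-3-bromo-4-chloro-4-methyl-1-(2-methylbut-3-en-2-yl)cyclohexyl]ethan-1-one | CC(=O)[C@]1(C(C)(C)C=C)CC[C@@](C)(Cl)[C@H](Br)C1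
F6 | step 3 | rac-4-methyl-1-(2-methylbut-3-en-2-yl)cyclohex-3-ene-1-carbaldehyde | O=CC1(C(C)(C)C=C)CCC(C)=CC1
F7 | step 3 | rac-4-methyl-1-(2-methylbut-3-en-2-yl)cyclohex-3-ene-1-carboxylic acid | OC(=O)C1(C(C)(C)C=C)CCC(C)=CC1
F8 | step 3 | 1-phenylethylammonium (R)-4-methyl-1-(2-methylbut-3-en-2-yl)cyclohex-3-ene-1-carboxylate (one amine enantiomer, its stereocentre left unspecified in the SMILES) | CC([NH3+])c1ccccc1.[O-]C(=O)[C@]1(C(C)(C)C=C)CCC(C)=CC1
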